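**Plan**

1. Retrosynthetic cuts: C1–C7 (ring A ketone plus C7 iodide); the C15–O bond (through a C17→C15 lactone); C11–C16 and C12–C13 together (intramolecular [4+2]); C16=C15 and C14=C13 (two Wittig steps); C8–C7 (auxiliary hydroxymethylation); C10–C11 and C12–Br (carbomagnesiation of propargyl alcohol).
2. Enabling feature: the angular carbon C11 (bearing C17) lies between the bromide carbon C12 and the fusion carbon C16, so a (Z)-β-bromo enal C11=C12 (C17 as formyl) tied through C10–C9–C8 to the diene C16=C15–C14=C13 maps onto ring B (C8–C9–C10–C11–C16) and ring C (C11–C12–C13–C14–C15–C16) in one cycloaddition.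
3. Forward order: open chain C17–C11(=C12HBr)–C10–C9–C8–C16, then the diene, then rings B and C together, then the lactone bridge to C15, then union with ring A (made separately by bromonium cyclisation), acetylation at C1 and reductive opening of the lactone.
4. Stereochemistry: C8 from the (R)-4-benzyloxazolidinone; C11, C12 and C16 from the cycloaddition ((Z)-olefin gives Br cis to C17, formyl-endo gives trans fusion, 1,3-allylic strain at C8 selects the diene face); C15 from intramolecular lactonisation; C4 from resolution of the bromoketone as its (R,R)-hydrobenzoin ketal; C1 from equatorial addition to that ketone.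
5. Numbering: ring A C1(OAc), C2, C3, C4(Br), C5(Me2), C6; link C7; ring B C8, C9, C10, C11, C16; ring C C11, C12(Br), C13, C14, C15(Me,OH), C16; C17 is the CH2OH carbon.

Key step: step 14

Assumption: the two hydrobenzoin ketals of the racemic bromoketone are taken to be separable on silica or by crystallisation, and the retained ketal would be assigned by X-ray analysis (bromine as heavy atom).

Step 1
Reactants: 1 prop-2-yn-1-ol; 2 5-bromopent-1-ene
Product: 5 (2Z)-2-(bromomethylidene)hept-6-en-1-ol, via pent-4-enylmagnesium bromide 3 (not isolated), via alkenylmagnesium alkoxide 4 (not isolated)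
Conditions: 2, Mg, THF, rt (2.5 equiv of 3); then 1, CuI (10 mol %), THF, −10 °C → rt; then N-bromosuccinimide, −78 → 0 °C
Reagents that add atoms: N-bromosuccinimide, O=C1CCC(=O)N1Br
Why: Copper-catalysed anti-carbomagnesiation of propargyl alcohol should put the pentenyl group on C11 and magnesium on C12 cis to the alkoxymethyl group through a five-membered chelate, so that brominolysis of the C–Mg bond with retention fixes the (Z)-geometry (Br cis to C17).

Step 2
Reactants: 5 (2Z)-2-(bromomethylidene)hept-6-en-1-ol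
Product: 6 (2Z)-2-(bromomethylidene)hept-6-en-1-yl 2,2-dimethylpropanoate
Conditions: t-BuCOCl, pyridine, DMAP (cat.), CH2Cl2, 0 °C → rt
Reagents that add atoms: pivaloyl chloride, CC(C)(C)C(Cl)=O
Why: DMAP-catalysed acylation of the primary allylic alcohol should be clean, and the pivalate is chosen because it should survive the titanium enolate, borohydride and ylide steps that follow.

Step 3
Reactants: 6 (2Z)-2-(bromomethylidene)hept-6-en-1-yl 2,2-dimethylpropanoate
Product: 7 (2Z)-2-(bromomethylidene)-6-oxohexyl 2,2-dimethylpropanoate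
Conditions: OsO4 (cat.), NaIO4, 2,6-lutidine, dioxane–H2O, rt
Reagents that add atoms: sodium periodate (oxygen delivered through OsO4), [Na+].[O-][I](=O)(=O)=O
Why: Lemieux–Johnson cleavage should take the electron-richer monosubstituted olefin and leave the trisubstituted, deactivated bromoalkene untouched, giving the C16 aldehyde.

Step 4
Reactants: 7 (2Z)-2-(bromomethylidene)-6-oxohexyl 2,2-dimethylpropanoate
Product: 8 (5Z)-5-(bromomethylidene)-6-[(2,2-dimethylpropanoyl)oxy]hexanoic acid
Conditions: NaClO2, NaH2PO4, 2-methylbut-2-ene, t-BuOH–H2O, 0 °C → rt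
Reagents that add atoms: sodium chlorite, [Na+].[O-]Cl=O
Why: Pinnick oxidation converts the aldehyde into the acid under buffered conditions that should neither isomerise the bromoalkene nor cleave the pivalate.

Step 5
Reactants: 8 (5Z)-5-(bromomethylidene)-6-[(2,2-dimethylpropanoyl)oxy]hexanoic acid
Product: 10 (4R)-4-benzyl-3-{(5Z)-5-(bromomethylidene)-6-[(2,2-dimethylpropanoyl)oxy]hexanoyl}-1,3-oxazolidin-2-one, via mixed pivalic anhydride 9 (not isolated)
Conditions: t-BuCOCl, Et3N, THF, −20 °C; then LiCl, (4R)-4-benzyl-1,3-oxazolidin-2-one, −20 °C → rt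
Reagents that add atoms: (4R)-4-benzyl-1,3-oxazolidin-2-one, O=C1N[C@H](Cc2ccccc2)CO1
Why: N-Acylation of the Evans oxazolidinone through the mixed anhydride should occur at the less hindered carbonyl of the anhydride without any strong base.

Step 6
Reactants: 10 (4R)-4-benzyl-3-{(5Z)-5-(bromomethylidene)-6-[(2,2-dimethylpropanoyl)oxy]hexanoyl}-1,3-oxazolidin-2-one
Product: 12 (4R)-4-benzyl-3-{(2S,5Z)-5-(bromomethylidene)-6-[(2,2-dimethylpropanoyl)oxy]-2-(hydroxymethyl)hexanoyl}-1,3-oxazolidin-2-one, via chlorotitanium enolate 11 (not isolated)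
Conditions: TiCl4, i-Pr2NEt, CH2Cl2, 0 °C; then 1,3,5-trioxane, TiCl4, 0 °C
Reagents that add atoms: 1,3,5-trioxane, C1OCOCO1
Why: In this Evans hydroxymethylation the chelated (Z)-titanium enolate should take up formaldehyde (released from trioxane) on the face opposite the benzyl group, which introduces C7 and sets C8 in the configuration required by the target.

Step 7
Reactants: 12 (4R)-4-benzyl-3-{(2S,5Z)-5-(bromomethylidene)-6-[(2,2-dimethylpropanoyl)oxy]-2-(hydroxymethyl)hexanoyl}-1,3-oxazolidin-2-one
Product: 13 (4R)-4-benzyl-3-{(2S,5Z)-5-(bromomethylidene)-2-({[tert-butyl(dimethyl)silyl]oxy}methyl)-6-[(2,2-dimethylpropanoyl)oxy]hexanoyl}-1,3-oxazolidin-2-one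
Conditions: t-BuMe2SiCl, imidazole, DMF, rt
Reagents that add atoms: tert-butyl(chloro)dimethylsilane, CC(C)(C)[Si](C)(C)Cl
Why: Silylation of the primary alcohol protects the C7 oxygen and blocks retro-aldol loss of formaldehyde.

Step 8
Reactants: 13 (4R)-4-benzyl-3-{(2S,5Z)-5-(bromomethylidene)-2-({[tert-butyl(dimethyl)silyl]oxy}methyl)-6-[(2,2-dimethylpropanoyl)oxy]hexanoyl}-1,3-oxazolidin-2-one
Product: 14 (2Z,5R)-2-(bromomethylidene)-5-({[tert-butyl(dimethyl)silyl]oxy}methyl)-6-hydroxyhexyl 2,2-dimethylpropanoate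
Conditions: LiBH4, MeOH (1 equiv), THF, 0 °C
Reagents that add atoms: none
Why: Reductive cleavage of the imide with LiBH4 should give the C16 primary alcohol and the recoverable auxiliary without touching the hindered pivalate or C8.

Step 9
Reactants: 14 (2Z,5R)-2-(bromomethylidene)-5-({[tert-butyl(dimethyl)silyl]oxy}methyl)-6-hydroxyhexyl 2,2-dimethylpropanoate
Product: 15 (2Z,5S)-2-(bromomethylidene)-5-({[tert-butyl(dimethyl)silyl]oxy}methyl)-6-oxohexyl 2,2-dimethylpropanoate
Conditions: Dess–Martin periodinane, NaHCO3, CH2Cl2, 0 °C → rt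
Reagents that add atoms: none
Why: Dess–Martin oxidation under buffered, non-basic conditions should give the α-branched aldehyde without epimerising C8 or eliminating the β-silyloxy group.

Step 10
Reactants: 15 (2Z,5S)-2-(bromomethylidene)-5-({[tert-butyl(dimethyl)silyl]oxy}methyl)-6-oxohexyl 2,2-dimethylpropanoate; 16 2-(triphenyl-λ5-phosphanylidene)propanal
Product: 17 (2Z,5R,6E)-2-(bromomethylidene)-5-({[tert-butyl(dimethyl)silyl]oxy}methyl)-7-methyl-8-oxooct-6-en-1-yl 2,2-dimethylpropanoate
Conditions: toluene, 80 °C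
Reagents that add atoms: none
Why: Wittig olefination with the stabilised formyl ylide should give the (E)-trisubstituted enal C16=C15 (methyl cis to C8) under neutral conditions that preserve C8.

Step 11
Reactants: 17 (2Z,5R,6E)-2-(bromomethylidene)-5-({[tert-butyl(dimethyl)silyl]oxy}methyl)-7-methyl-8-oxooct-6-en-1-yl 2,2-dimethylpropanoate
Product: 18 (2Z,5R,6E)-2-(bromomethylidene)-5-({[tert-butyl(dimethyl)silyl]oxy}methyl)-7-methylnona-6,8-dien-1-yl 2,2-dimethylpropanoate
Conditions: Ph3PCH3Br, KN(SiMe3)2, THF, −78 → 0 °C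
Reagents that add atoms: methyltriphenylphosphonium bromide, C[P+](c1ccccc1)(c1ccccc1)c1ccccc1.[Br-]
Why: Wittig methylenation of the enal by 1,2-addition of the non-stabilised ylide should complete the (E)-diene C16=C15–C14=C13.

Step 12
Reactants: 18 (2Z,5R,6E)-2-(bromomethylidene)-5-({[tert-butyl(dimethyl)silyl]oxy}methyl)-7-methylnona-6,8-dien-1-yl 2,2-dimethylpropanoate
Product: 19 (2Z,5R,6E)-2-(bromomethylidene)-5-({[tert-butyl(dimethyl)silyl]oxy}methyl)-7-methylnona-6,8-dien-1-ol
Conditions: iBu2AlH (2.2 equiv), CH2Cl2, −78 °C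
Reagents that add atoms: none
Why: Reductive ester cleavage with iBu2AlH at low temperature should free the C17 alcohol and leave the silyl ether, the diene and the alkenyl bromide intact.

Step 13
Reactants: 19 (2Z,5R,6E)-2-(bromomethylidene)-5-({[tert-butyl(dimethyl)silyl]oxy}methyl)-7-methylnona-6,8-dien-1-ol
Product: 20 (2Z,5R,6E)-2-(bromomethylidene)-5-({[tert-butyl(dimethyl)silyl]oxy}methyl)-7-methylnona-6,8-dienal
Conditions: Dess–Martin periodinane, NaHCO3, CH2Cl2, 0 °C
Reagents that add atoms: none
Why: Dess–Martin oxidation of the allylic alcohol should give the (Z)-β-bromo enal without the acid, base or halide that could isomerise the bromoalkene.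

Step 14
Reactants: 20 (2Z,5R,6E)-2-(bromomethylidene)-5-({[tert-butyl(dimethyl)silyl]oxy}methyl)-7-methylnona-6,8-dienal
Product: 21 (1R,3aS,4S,7aR)-4-bromo-1-({[tert-butyl(dimethyl)silyl]oxy}methyl)-7-methyl-1,2,3,4,5,7a-hexahydro-3aH-indene-3a-carbaldehyde
Conditions: Me2AlCl (1.1 equiv), CH2Cl2, −78 → −30 °C
Reagents that add atoms: none
Why: Me2AlCl binds the formyl oxygen and lowers the LUMO of the (Z)-β-bromo enal, which should then add to the tethered (E)-diene in one concerted, suprafacial [4+2] cycloaddition forming C11–C16 and C12–C13; the closest known reaction type is the Lewis-acid-promoted intramolecular Diels–Alder reaction of 1,3,8-nonatrienes to trans-hydrindenes. Ring C (C11–C12–C13–C14–C15–C16) closes directly as the cyclohexene of the [4+2] array, and ring B (C8–C9–C10–C11–C16) closes at the same time because the tether C8–C9–C10 already joins the diene terminus C16 to the dienophile carbon C11, so that the C11–C16 bond completes the five-membered ring. C12 is controlled by the (Z)-olefin geometry, which the suprafacial addition copies into the cis relation of bromine and C17; C11 and C16 are controlled relative to each other by the transition state with the aluminium-bound formyl group endo and the tether exo, which gives the trans ring fusion; their absolute sense is controlled by C8, whose C–H bond lies in the diene plane to avoid 1,3-allylic strain with the C15 methyl group, so that the dienophile arrives on the face carrying C9 and C7 ends on the face opposite C17. The step needs formyl-endo/tether-exo selectivity and attack on one diene face: the first should be secured by the endo preference of a Lewis-acid-complexed aldehyde (bromine is endo in the same transition state), the second by the C15 methyl group cis to C8 on the (E)-diene. Regiochemistry is fixed by the tether, and the low temperature should keep the alkenyl bromide from isomerising or exchanging halide before it cyclises.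

Step 15
Reactants: 21 (1R,3aS,4S,7aR)-4-bromo-1-({[tert-butyl(dimethyl)silyl]oxy}methyl)-7-methyl-1,2,3,4,5,7a-hexahydro-3aH-indene-3a-carbaldehyde
Product: 22 (1R,3aS,4S,7aR)-4-bromo-1-({[tert-butyl(dimethyl)silyl]oxy}methyl)-7-methyl-1,2,3,4,5,7a-hexahydro-3aH-indene-3a-carboxylic acid
Conditions: NaClO2, NaH2PO4, 2-methylbut-2-ene, t-BuOH–H2O, 0 °C → rt
Reagents that add atoms: sodium chlorite, [Na+].[O-]Cl=O
Why: Pinnick oxidation of the neopentyl aldehyde should give the C17 acid while the scavenger protects the ring olefin from hypochlorite.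

Step 16
Reactants: 22 (1R,3aS,4S,7aR)-4-bromo-1-({[tert-butyl(dimethyl)silyl]oxy}methyl)-7-methyl-1,2,3,4,5,7a-hexahydro-3aH-indene-3a-carboxylic acid
Product: 23 lactone alcohol (C17 carbonyl bonded through oxygen to C15; C8 bears CH2OH)
Conditions: CF3CO2H–H2O (9:1), 0 °C → rt; aq. NaHCO3 work-up
Reagents that add atoms: none
Why: In this acid-mediated protolactonisation the olefin is protonated at C14 and the tertiary C15 cation is captured by the axial C17 carboxyl group, which can reach C15 only on its own face, so that C15 is set with oxygen cis to C17 and methyl trans, while the same acid removes the primary silyl ether.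

Step 17
Reactants: 23 lactone alcohol
Product: 24 lactone iodide (C7 iodide of 23)
Conditions: I2, PPh3, imidazole, CH2Cl2, 0 °C → rt
Reagents that add atoms: iodine, II
Why: Appel-type iodination of the primary alcohol proceeds by SN2 at C7, where no stereocentre is involved, and should leave the lactone and the hindered secondary bromide alone.

Step 18
Reactants: 25 tert-butyl 3-oxobutanoate; 26 1-bromo-3-methylbut-2-ene
Product: 28 tert-butyl 7-methyl-3-oxooct-6-enoate, via acetoacetate dianion 27 (not isolated)
Conditions: NaH, THF, 0 °C; n-BuLi, 0 °C; then 26, 0 °C → rt; aq. NH4Cl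
Reagents that add atoms: none
Why: In this dianion γ-alkylation of an acetoacetate the more basic terminal carbanion should be alkylated by the primary allylic bromide.

Step 19
Reactants: 28 tert-butyl 7-methyl-3-oxooct-6-enoate
Product: 29 tert-butyl 5-bromo-6,6-dimethyl-2-oxocyclohexane-1-carboxylate (racemic)
Conditions: Et2SBr·SbCl5Br (BDSB), MeNO2, −25 °C
Reagents that add atoms: bromodiethylsulfonium bromopentachloroantimonate, CC[S+](Br)CC.Cl[Sb-](Cl)(Cl)(Cl)(Cl)Br
Why: In this bromonium-induced cation–olefin cyclisation the electrophilic bromine should add to the trisubstituted olefin and the enol carbon of the β-keto ester should close the six-membered ring at the tertiary carbon, which places bromine on C4 next to the gem-dimethyl carbon without any substitution at a neopentyl centre.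

Step 20
Reactants: 29 tert-butyl 5-bromo-6,6-dimethyl-2-oxocyclohexane-1-carboxylate
Product: 31 rac-4-bromo-3,3-dimethylcyclohexan-1-one, via β-keto acid 30 (not isolated)
Conditions: CF3CO2H, CH2Cl2, rt; then toluene, 80 °C
Reagents that add atoms: none
Why: Acidolysis of the tert-butyl ester followed by thermal decarboxylation of the β-keto acid removes the activating ester under conditions that should not disturb the secondary bromide.

Step 21
Reactants: 31 rac-4-bromo-3,3-dimethylcyclohexan-1-one
Product: 32 (2R,3R,8S)-8-bromo-7,7-dimethyl-2,3-diphenyl-1,4-dioxaspiro[4.5]decane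
Conditions: (1R,2R)-1,2-diphenylethane-1,2-diol, pyridinium p-toluenesulfonate (cat.), benzene, reflux (Dean–Stark); separation of the two ketals on silica, then crystallisation
Reagents that add atoms: (1R,2R)-1,2-diphenylethane-1,2-diol, O[C@H](c1ccccc1)[C@H](O)c1ccccc1
Why: Ketalisation with the C2-symmetric diol is a classical resolution that turns the two enantiomers into separable diastereomers without creating a new stereocentre at the spiro carbon, and the (8S) ketal is kept because it carries the C4 configuration of the target.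

Step 22
Reactants: 32 (2R,3R,8S)-8-bromo-7,7-dimethyl-2,3-diphenyl-1,4-dioxaspiro[4.5]decane
Product: 33 (4S)-4-bromo-3,3-dimethylcyclohexan-1-one
Conditions: aq. HCl (2 M), THF, rt
Reagents that add atoms: water, O
Why: Acid-catalysed ketal hydrolysis returns the ketone, and C4 cannot epimerise because it is not α to the carbonyl group.

Step 23
Reactants: 24 lactone iodide; 33 (4S)-4-bromo-3,3-dimethylcyclohexan-1-one
Product: 35 tertiary alcohol (C1–OH, C1–C7 bond formed; lactone retained), via alkylsamarium diiodide 34 (not isolated)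
Conditions: SmI2 (2.5 equiv), NiI2 (2 mol %), THF, 0 °C → rt (24 and 33 added together)
Reagents that add atoms: none
Why: In this samarium Barbier reaction SmI2 should reduce the primary iodide much faster than the secondary bromides or the lactone, and the alkylsamarium should add to the ketone from the equatorial direction, anti to the axial C5 methyl group, on the chair that holds C4–Br equatorial (the other chair would put bromine axial on the face of approach), which sets C1 with oxygen cis to bromine.

Step 24
Reactants: 35 tertiary alcohol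
Product: 36 tertiary acetate (C1–OAc; lactone retained)
Conditions: Ac2O, Me3SiOTf (cat.), CH2Cl2, −20 → 0 °C
Reagents that add atoms: acetic anhydride, CC(=O)OC(C)=O
Why: Lewis-acid-catalysed acetylation should overcome the hindrance of the axial tertiary alcohol without breaking the C1–O bond, while the lactone still masks the C15 and C17 oxygens so that only C1–OH is acylated.

Step 25
Reactants: 36 tertiary acetate
Product: 38 target CNP0182818.1, via lactol 37 (not isolated)
Conditions: iBu2AlH (1.1 equiv), CH2Cl2, −78 °C; then MeOH, NaBH4, −78 → 0 °C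
Reagents that add atoms: none
Why: Partial reduction of the strained bicyclic γ-lactone with one equivalent of iBu2AlH should stop at the lactol, whose open hydroxy aldehyde form is then reduced by NaBH4 to free the C17 CH2OH and the C15 tertiary alcohol, while the hindered tertiary acetate and the secondary bromides should survive both hydrides.

**Compound list**

1 | prop-2-yn-1-ol | C#CCO | starting material
2 | 5-bromopent-1-ene | C=CCCCBr | starting material
3 | pent-4-en-1-ylmagnesium bromide | C=CCCC[Mg]Br | intermediate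
4 | bromomagnesium (2Z)-2-[(bromomagnesio)methylidene]hept-6-en-1-olate (Mg on C12 cis to the CH2O group) | C=CCCC/C(CO[Mg]Br)=C/[Mg]Br | intermediate
5 | (2Z)-2-(bromomethylidene)hept-6-en-1-ol | C=CCCC/C(CO)=C/Br | intermediate
6 | (2Z)-2-(bromomethylidene)hept-6-en-1-yl 2,2-dimethylpropanoate | C=CCCC/C(COC(=O)C(C)(C)C)=C/Br | intermediate
7 | (2Z)-2-(bromomethylidene)-6-oxohexyl 2,2-dimethylpropanoate | O=CCCC/C(COC(=O)C(C)(C)C)=C/Br | intermediate
8 | (5Z)-5-(bromomethylidene)-6-[(2,2-dimethylpropanoyl)oxy]hexanoic acid | OC(=O)CCC/C(COC(=O)C(C)(C)C)=C/Br | intermediate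
9 | (5Z)-5-(bromomethylidene)-6-[(2,2-dimethylpropanoyl)oxy]hexanoic 2,2-dimethylpropanoic anhydride | CC(C)(C)C(=O)OC(=O)CCC/C(COC(=O)C(C)(C)C)=C/Br | intermediate
10 | (4R)-4-benzyl-3-{(5Z)-5-(bromomethylidene)-6-[(2,2-dimethylpropanoyl)oxy]hexanoyl}-1,3-oxazolidin-2-one | O=C(CCC/C(COC(=O)C(C)(C)C)=C/Br)N1[C@H](Cc2ccccc2)COC1=O | intermediate
11 | trichlorotitanium (Z)-enolate of 10 (O–Ti cis to C9) | Cl[Ti](Cl)(Cl)O/C(=C\CC/C(COC(=O)C(C)(C)C)=C/Br)N1[C@H](Cc2ccccc2)COC1=O | intermediate
12 | (4R)-4-benzyl-3-{(2S,5Z)-5-(bromomethylidene)-6-[(2,2-dimethylpropanoyl)oxy]-2-(hydroxymethyl)hexanoyl}-1,3-oxazolidin-2-one | OC[C@H](CC/C(COC(=O)C(C)(C)C)=C/Br)C(=O)N1[C@H](Cc2ccccc2)COC1=O | intermediate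
13 | (4R)-4-benzyl-3-{(2S,5Z)-5-(bromomethylidene)-2-({[tert-butyl(dimethyl)silyl]oxy}methyl)-6-[(2,2-dimethylpropanoyl)oxy]hexanoyl}-1,3-oxazolidin-2-one | CC(C)(C)[Si](C)(C)OC[C@H](CC/C(COC(=O)C(C)(C)C)=C/Br)C(=O)N1[C@H](Cc2ccccc2)COC1=O | intermediate
14 | (2Z,5R)-2-(bromomethylidene)-5-({[tert-butyl(dimethyl)silyl]oxy}methyl)-6-hydroxyhexyl 2,2-dimethylpropanoate | CC(C)(C)[Si](C)(C)OC[C@H](CC/C(COC(=O)C(C)(C)C)=C/Br)CO | intermediate
15 | (2Z,5S)-2-(bromomethylidene)-5-({[tert-butyl(dimethyl)silyl]oxy}methyl)-6-oxohexyl 2,2-dimethylpropanoate | CC(C)(C)[Si](C)(C)OC[C@H](CC/C(COC(=O)C(C)(C)C)=C/Br)C=O | intermediate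
16 | 2-(triphenyl-λ5-phosphanylidene)propanal | CC(C=O)=P(c1ccccc1)(c1ccccc1)c1ccccc1 | starting material
17 | (2Z,5R,6E)-2-(bromomethylidene)-5-({[tert-butyl(dimethyl)silyl]oxy}methyl)-7-methyl-8-oxooct-6-en-1-yl 2,2-dimethylpropanoate | CC(C)(C)[Si](C)(C)OC[C@H](CC/C(COC(=O)C(C)(C)C)=C/Br)/C=C(\C)C=O | intermediate
18 | (2Z,5R,6E)-2-(bromomethylidene)-5-({[tert-butyl(dimethyl)silyl]oxy}methyl)-7-methylnona-6,8-dien-1-yl 2,2-dimethylpropanoate | CC(C)(C)[Si](C)(C)OC[C@H](CC/C(COC(=O)C(C)(C)C)=C/Br)/C=C(\C)C=C | intermediate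
19 | (2Z,5R,6E)-2-(bromomethylidene)-5-({[tert-butyl(dimethyl)silyl]oxy}methyl)-7-methylnona-6,8-dien-1-ol | CC(C)(C)[Si](C)(C)OC[C@H](CC/C(CO)=C/Br)/C=C(\C)C=C | intermediate
20 | (2Z,5R,6E)-2-(bromomethylidene)-5-({[tert-butyl(dimethyl)silyl]oxy}methyl)-7-methylnona-6,8-dienal | CC(C)(C)[Si](C)(C)OC[C@H](CC/C(C=O)=C/Br)/C=C(\C)C=C | intermediate
21 | (1R,3aS,4S,7aR)-4-bromo-1-({[tert-butyl(dimethyl)silyl]oxy}methyl)-7-methyl-1,2,3,4,5,7a-hexahydro-3aH-indene-3a-carbaldehyde (trans-fused; Br cis to CHO) | CC(C)(C)[Si](C)(C)OC[C@@H]1CC[C@]2(C=O)[C@@H](Br)CC=C(C)[C@@H]12 | intermediate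
22 | (1R,3aS,4S,7aR)-4-bromo-1-({[tert-butyl(dimethyl)silyl]oxy}methyl)-7-methyl-1,2,3,4,5,7a-hexahydro-3aH-indene-3a-carboxylic acid | CC(C)(C)[Si](C)(C)OC[C@@H]1CC[C@]2(C(O)=O)[C@@H](Br)CC=C(C)[C@@H]12 | intermediate
23 | lactone alcohol: trans-fused bromo hydrindane with the γ-lactone C17(=O)–O–C15 on the face of C17, C12–Br cis to C17, C15 methyl on the other face, C8–CH2OH trans to C17 | OC[C@@H]1CC[C@]2(C(=O)O3)[C@@H](Br)CC[C@]3(C)[C@@H]12 | intermediate
24 | lactone iodide: as 23 with C7–I in place of C7–OH | IC[C@@H]1CC[C@]2(C(=O)O3)[C@@H](Br)CC[C@]3(C)[C@@H]12 | intermediate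
25 | tert-butyl 3-oxobutanoate | CC(=O)CC(=O)OC(C)(C)C | starting material
26 | 1-bromo-3-methylbut-2-ene | CC(C)=CCBr | starting material
27 | lithium sodium dianion (bis-enolate) of tert-butyl 3-oxobutanoate | C=C([O-])C=C([O-])OC(C)(C)C.[Na+].[Li+] | intermediate
28 | tert-butyl 7-methyl-3-oxooct-6-enoate | CC(C)=CCCC(=O)CC(=O)OC(C)(C)C | intermediate
29 | tert-butyl 5-bromo-6,6-dimethyl-2-oxocyclohexane-1-carboxylate (racemic) | CC(C)(C)OC(=O)C1C(=O)CCC(Br)C1(C)C | intermediate
30 | 5-bromo-6,6-dimethyl-2-oxocyclohexane-1-carboxylic acid (racemic) | OC(=O)C1C(=O)CCC(Br)C1(C)C | intermediate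
31 | rac-4-bromo-3,3-dimethylcyclohexan-1-one | CC1(C)CC(=O)CCC1Br | intermediate
32 | (2R,3R,8S)-8-bromo-7,7-dimethyl-2,3-diphenyl-1,4-dioxaspiro[4.5]decane | C12(CC[C@H](Br)C(C)(C)C1)O[C@H](c3ccccc3)[C@@H](c3ccccc3)O2 | intermediate
33 | (4S)-4-bromo-3,3-dimethylcyclohexan-1-one | O=C1CC[C@H](Br)C(C)(C)C1 | intermediate
34 | alkylsamarium diiodide: as 24 with C7–SmI2 in place of C7–I | I[Sm](I)C[C@@H]1CC[C@]2(C(=O)O3)[C@@H](Br)CC[C@]3(C)[C@@H]12 | intermediate
35 | tertiary alcohol: (1S,4S)-4-bromo-3,3-dimethylcyclohexan-1-ol joined at C1 through C7 to C8 of the bromo lactone; OH cis to the ring A bromine | O[C@]1(C[C@@H]2CC[C@]3(C(=O)O4)[C@@H](Br)CC[C@]4(C)[C@@H]23)CC[C@H](Br)C(C)(C)C1 | intermediate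
36 | tertiary acetate: C1 acetate of 35 | CC(=O)O[C@]1(C[C@@H]2CC[C@]3(C(=O)O4)[C@@H](Br)CC[C@]4(C)[C@@H]23)CC[C@H](Br)C(C)(C)C1 | intermediate
37 | lactol: as 36 with the lactone carbonyl C17 reduced to the cyclic hemiacetal (both anomers) | CC(=O)O[C@]1(C[C@@H]2CC[C@]3(C(O)O4)[C@@H](Br)CC[C@]4(C)[C@@H]23)CC[C@H](Br)C(C)(C)C1 | intermediate
38 | CNP0182818.1: (1S,4S)-4-bromo-1-{[(1S,3aS,4S,7R,7aS)-4-bromo-7-hydroxy-3a-(hydroxymethyl)-7-methyloctahydro-1H-inden-1-yl]methyl}-3,3-dimethylcyclohexyl acetate | CC(=O)O[C@]1(C[C@@H]2CC[C@]3(CO)[C@@H](Br)CC[C@@](C)(O)[C@@H]23)CC[C@H](Br)C(C)(C)C1 | target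

**Step count**

Total: 25 steps. Longest linear sequence: 20 steps (steps 1–17, then 23–25, from prop-2-yn-1-ol); ring A takes 5 steps (18–22).

**Steps most likely to fail**

Step 14. What may go wrong: on the aluminium Lewis acid the β-bromo enal may exchange bromide for chloride or isomerise from (Z) to (E) by conjugate addition–elimination, and the formyl-endo preference may erode so that cis-fused material forms. The fallback changes the activating group and removes the Lewis acid. It sets out from 20, which is oxidised (NaClO2, NaH2PO4, 2-methylbut-2-ene) to the (Z)-bromoacrylic acid F1 and methylated with Me3SiCHN2 to the methyl (Z)-bromoacrylate triene F2. F2 is cyclised purely thermally (toluene, 2,6-di-tert-butyl-4-methylphenol, 170 °C, sealed tube) to the methyl ester adduct F3, whose hindered ester is cleaved with trimethyltin hydroxide (1,2-dichloroethane, 80 °C). This comes back to the route at 22.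

Step 23. What may go wrong: SmI2 may also reduce the two secondary C–Br bonds or couple the ketone reductively, and the ketone may react through its other chair so that facial selectivity at C1 is poor. The fallback replaces the single-electron Barbier coupling by a polar organocerium addition on a substrate whose lactone is masked. It sets out from 23, which is reduced with iBu2AlH to the lactol F4 and converted with MeOH and pyridinium p-toluenesulfonate into the methyl acetal alcohol F5. Iodination (I2, PPh3, imidazole) gives the acetal iodide F6; iodine–lithium exchange (t-BuLi, Et2O–pentane, −78 °C) gives the alkyllithium F7, and transmetalation with CeCl3 gives the alkylcerium dichloride F8. F8, which is bulky and non-basic, is added to 33 at −78 °C to give the acetal tertiary alcohol F9, and acetylation (Ac2O, DMAP, Et3N) gives the acetal acetate F10. Hydrolysis of the acetal with aqueous acetic acid comes back to the route at 37, which is reduced with NaBH4 as in step 25.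

Step 25. What may go wrong: hydride attack on the C1 acetate competes with reduction of the lactone, so that the acetyl group is lost. The fallback reverses the order of reduction and acetylation. It sets out from 35, which is reduced with excess iBu2AlH at −78 °C to the lactol tertiary alcohol F11. Exhaustive acetylation (Ac2O, DMAP, Et3N, 40 °C) gives the diacetate F12, and hydrazine acetate in DMF removes only the anomeric acetate. This comes back to the route at 37, which is reduced with NaBH4 as in step 25.

**Further compounds**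

F1 | step 14 | (2Z,5R,6E)-2-(bromomethylidene)-5-({[tert-butyl(dimethyl)silyl]oxy}methyl)-7-methylnona-6,8-dienoic acid | CC(C)(C)[Si](C)(C)OC[C@H](CC/C(C(O)=O)=C/Br)/C=C(\C)C=C
F2 | step 14 | methyl (2Z,5R,6E)-2-(bromomethylidene)-5-({[tert-butyl(dimethyl)silyl]oxy}methyl)-7-methylnona-6,8-dienoate | CC(C)(C)[Si](C)(C)OC[C@H](CC/C(C(=O)OC)=C/Br)/C=C(\C)C=C
F3 | step 14 | methyl (1R,3aS,4S,7aR)-4-bromo-1-({[tert-butyl(dimethyl)silyl]oxy}methyl)-7-methyl-1,2,3,4,5,7a-hexahydro-3aH-indene-3a-carboxylate | CC(C)(C)[Si](C)(C)OC[C@@H]1CC[C@]2(C(=O)OC)[C@@H](Br)CC=C(C)[C@@H]12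
F4 | step 23 | lactol of 23 (C17 hemiacetal, both anomers; C7–OH free) | OC[C@@H]1CC[C@]2(C(O)O3)[C@@H](Br)CC[C@]3(C)[C@@H]12
F5 | step 23 | methyl acetal alcohol (C17 methyl acetal of F4) | OC[C@@H]1CC[C@]2(C(OC)O3)[C@@H](Br)CC[C@]3(C)[C@@H]12
F6 | step 23 | methyl acetal iodide (C7–I) | IC[C@@H]1CC[C@]2(C(OC)O3)[C@@H](Br)CC[C@]3(C)[C@@H]12
F7 | step 23 | alkyllithium (C7–Li) of the methyl acetal | [Li]C[C@@H]1CC[C@]2(C(OC)O3)[C@@H](Br)CC[C@]3(C)[C@@H]12
F8 | step 23 | alkylcerium dichloride (C7–CeCl2) of the methyl acetal | Cl[Ce](Cl)C[C@@H]1CC[C@]2(C(OC)O3)[C@@H](Br)CC[C@]3(C)[C@@H]12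
F9 | step 23 | acetal tertiary alcohol (as 35 with the C17 methyl acetal in place of the lactone) | O[C@]1(C[C@@H]2CC[C@]3(C(OC)O4)[C@@H](Br)CC[C@]4(C)[C@@H]23)CC[C@H](Br)C(C)(C)C1
F10 | step 23 | acetal acetate (C1 acetate of F9) | CC(=O)O[C@]1(C[C@@H]2CC[C@]3(C(OC)O4)[C@@H](Br)CC[C@]4(C)[C@@H]23)CC[C@H](Br)C(C)(C)C1
F11 | step 25 | lactol tertiary alcohol (as 35 with the lactone reduced to the hemiacetal) | O[C@]1(C[C@@H]2CC[C@]3(C(O)O4)[C@@H](Br)CC[C@]4(C)[C@@H]23)CC[C@H](Br)C(C)(C)C1
F12 | step 25 | diacetate (C1 acetate and anomeric acetate of F11) | CC(=O)O[C@]1(C[C@@H]2CC[C@]3(C(OC(C)=O)O4)[C@@H](Br)CC[C@]4(C)[C@@H]23)CC[C@H](Br)C(C)(C)C1
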